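**Plan**

1. Locants used throughout: C19 lactone carbonyl, C4 its quaternary α-carbon, C1–C3 the ring CH2 groups, C10 the quaternary carbon bearing the C9 ketone, C5 the ring-fusion CH, C6 the lactone O–CH, C7 the CH–OAc carbon, C8 the acetyl carbonyl.
2. Retrosynthetic cuts, in order: C9–C11 (Grignard) and the C8 ketal; the C6–O lactone bond together with the C7–O bond (back to an E-C6=C7 alkene and a free C19 acid); C4–C5 of ring A, which reconnects C19 to O–C7 as a ten-membered lactone; then the ester bond, C3–C4, C6–C7 and the C5≡C6 homologation.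
3. Enabling feature: on the cyclohexane (ring A) the C19 carboxyl on quaternary C4 and the C6 branch on C5 are cis, and the C6/C7 oxygens trace back to a C6=C7 alkene, so C19–C4–C5–C6=C7 is the γ,δ-unsaturated acid left by a [3,3] shift of the C19 ester of a C7 allylic alcohol.
4. Forward: a C10 quaternary alkyne is acylated (C6–C7), reduced, extended with propionate (C3–C4), semi-hydrogenated and lactonised to the ten-membered ring; the ring contraction closes ring A, epoxide opening closes the γ-lactone, and the acetate and the furyl ketone side chain come last.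
5. Stereochemistry: C10 from lipase desymmetrisation of a prochiral diol; a temporary C7 carbinol from asymmetric transfer hydrogenation, relayed to C5 and C4 by the [3,3] shift (ring-enforced boat); C6 and C7 from reagent-controlled epoxidation of the E-alkene and invertive lactonisation at C6.

Key step: step 16

Assumption: the lipase acetylates the hydroxymethyl arm that gives (R)-monoacetate 6 (if it prefers the other arm, oxidising and homologating the free arm first and silylating the acetate-derived arm afterwards leads to the same (S)-alkyne 10); 2-(furan-3-yl)ethanol 32 is taken as a catalogue compound.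

**Route**

Step 1
Reactants: 1 diethyl methylmalonate; 2 1-bromo-3-chloropropane
Product: 4 diethyl 2-(3-chloropropyl)-2-methylpropanedioate, via sodium enolate 3 (not isolated)
Conditions: NaH, THF/DMF, 0 °C; then 2, rt to 50 °C
Reagents that add atoms: none
Why: Malonic ester alkylation (SN2); the stabilised enolate displaces bromide far faster than chloride, so the chloride is kept as the later leaving group at C3.

Step 2
Reactants: 4 diethyl 2-(3-chloropropyl)-2-methylpropanedioate
Product: 5 2-(3-chloropropyl)-2-methylpropane-1,3-diol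
Conditions: LiAlH4, THF, 0 °C
Reagents that add atoms: none
Why: Hydride reduction of both esters; a primary alkyl chloride is not reduced at 0 °C, and the diol is prochiral at the future C10.

Step 3
Reactants: 5 2-(3-chloropropyl)-2-methylpropane-1,3-diol
Product: 6 (2R)-5-chloro-2-(hydroxymethyl)-2-methylpentyl acetate
Conditions: Pseudomonas fluorescens lipase, vinyl acetate, t-BuOMe, rt
Reagents that add atoms: vinyl acetate, CC(=O)OC=C
Why: Lipase-catalysed desymmetrising transesterification of a prochiral 2,2-disubstituted propane-1,3-diol; the enzyme acylates one enantiotopic arm irreversibly and thereby sets the quaternary centre C10.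

Step 4
Reactants: 6 (2R)-5-chloro-2-(hydroxymethyl)-2-methylpentyl acetate
Product: 7 (2S)-2-[(tert-butyldimethylsilyl)oxymethyl]-5-chloro-2-methylpentyl acetate
Conditions: t-BuMe2SiCl, imidazole, DMF, 0 °C
Reagents that add atoms: tert-butyldimethylsilyl chloride, CC(C)(C)[Si](C)(C)Cl
Why: Silylation of the free primary alcohol under mild base, where acetyl migration between the two arms (which would racemise C10) should not occur.

Step 5
Reactants: 7 (2S)-2-[(tert-butyldimethylsilyl)oxymethyl]-5-chloro-2-methylpentyl acetate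
Product: 8 (2S)-2-[(tert-butyldimethylsilyl)oxymethyl]-5-chloro-2-methylpentan-1-ol
Conditions: i-Bu2AlH, CH2Cl2, −78 °C
Reagents that add atoms: none
Why: Reductive cleavage of the acetate by a dialkylaluminium hydride at low temperature; no free alkoxide is generated in a protic medium, so 1,3-silyl migration and loss of enantiopurity are avoided.

Step 6
Reactants: 8 (2S)-2-[(tert-butyldimethylsilyl)oxymethyl]-5-chloro-2-methylpentan-1-ol
Product: 9 (2R)-2-[(tert-butyldimethylsilyl)oxymethyl]-5-chloro-2-methylpentanal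
Conditions: Dess–Martin periodinane, NaHCO3, CH2Cl2, 0 °C to rt
Reagents that add atoms: none
Why: Dess–Martin oxidation of a neopentyl primary alcohol; the aldehyde has no α-hydrogen and cannot epimerise.

Step 7
Reactants: 9 (2R)-2-[(tert-butyldimethylsilyl)oxymethyl]-5-chloro-2-methylpentanal
Product: 10 (2S)-tert-butyl{[2-(3-chloropropyl)-2-methylbut-3-yn-1-yl]oxy}dimethylsilane
Conditions: dimethyl (1-diazo-2-oxopropyl)phosphonate, K2CO3, MeOH, 0 °C to rt
Reagents that add atoms: dimethyl (1-diazo-2-oxopropyl)phosphonate, COP(=O)(OC)C(=[N+]=[N-])C(C)=O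
Why: Ohira–Bestmann variant of the Seyferth–Gilbert homologation; the added carbon becomes C6, and non-enolisable α-quaternary aldehydes are suitable substrates.

Step 8
Reactants: 11 ethyl pyruvate
Product: 12 ethyl 2-methyl-1,3-dioxolane-2-carboxylate
Conditions: ethylene glycol, p-TsOH (cat.), toluene, reflux, Dean–Stark
Reagents that add atoms: ethylene glycol, OCCO
Why: Acid-catalysed ketalisation with azeotropic removal of water; masks the future C8 ketone.

Step 9
Reactants: 12 ethyl 2-methyl-1,3-dioxolane-2-carboxylate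
Product: 13 N-methoxy-N,2-dimethyl-1,3-dioxolane-2-carboxamide
Conditions: MeNH(OMe)·HCl, i-PrMgCl, THF, −20 °C
Reagents that add atoms: N,O-dimethylhydroxylamine hydrochloride, CNOC.Cl
Why: Weinreb amide formation by aminolysis of the ester with the magnesium amide.

Step 10
Reactants: 10 (2S)-tert-butyl{[2-(3-chloropropyl)-2-methylbut-3-yn-1-yl]oxy}dimethylsilane; 13 N-methoxy-N,2-dimethyl-1,3-dioxolane-2-carboxamide
Product: 15 (4S)-4-[(tert-butyldimethylsilyl)oxymethyl]-7-chloro-4-methyl-1-(2-methyl-1,3-dioxolan-2-yl)hept-2-yn-1-one, via lithium acetylide 14 (not isolated)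
Conditions: n-BuLi, THF, −78 °C; then 13, −78 to 0 °C
Reagents that add atoms: none
Why: Acylation of a lithium acetylide by a Weinreb amide forms C6–C7; the chelated tetrahedral intermediate prevents over-addition, and the primary chloride is inert to the acetylide at low temperature.

Step 11
Reactants: 15 (4S)-4-[(tert-butyldimethylsilyl)oxymethyl]-7-chloro-4-methyl-1-(2-methyl-1,3-dioxolan-2-yl)hept-2-yn-1-one
Product: 16 (1R,4S)-4-[(tert-butyldimethylsilyl)oxymethyl]-7-chloro-4-methyl-1-(2-methyl-1,3-dioxolan-2-yl)hept-2-yn-1-ol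
Conditions: Ru[(S,S)-TsDPEN](p-cymene) (2 mol %), i-PrOH, rt
Reagents that add atoms: none
Why: Noyori asymmetric transfer hydrogenation of an α,β-acetylenic ketone; the (S,S)-catalyst treats the alkyne as the π-substituent and delivers hydride to the face that gives the temporary C7 carbinol, whose descriptor is R because the ketal carbon outranks the alkyne.

Step 12
Reactants: 16 (1R,4S)-4-[(tert-butyldimethylsilyl)oxymethyl]-7-chloro-4-methyl-1-(2-methyl-1,3-dioxolan-2-yl)hept-2-yn-1-ol
Product: 17 (1R,4S)-4-[(tert-butyldimethylsilyl)oxymethyl]-7-iodo-4-methyl-1-(2-methyl-1,3-dioxolan-2-yl)hept-2-yn-1-ol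
Conditions: NaI, NaHCO3, acetone, reflux
Reagents that add atoms: sodium iodide, [Na+].[I-]
Why: Finkelstein exchange driven by precipitation of NaCl; gives a leaving group suited to enolate alkylation.

Step 13
Reactants: 17 (1R,4S)-4-[(tert-butyldimethylsilyl)oxymethyl]-7-iodo-4-methyl-1-(2-methyl-1,3-dioxolan-2-yl)hept-2-yn-1-ol; 18 propanoic acid
Product: 20 (6S,9R)-6-[(tert-butyldimethylsilyl)oxymethyl]-9-hydroxy-2,6-dimethyl-9-(2-methyl-1,3-dioxolan-2-yl)non-7-ynoic acid (C2 epimers), via dilithium enediolate 19 (not isolated)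
Conditions: 18, LiN(i-Pr)2 (2 equiv per acid), THF/DMPU, 0 °C; then 17, 0 °C to rt (excess dianion)
Reagents that add atoms: none
Why: Alkylation of a carboxylic acid dianion by a primary iodide forms C3–C4 and gives the acid directly; the new C4 centre forms unselectively, which is harmless because C4 is enolised in step 16, and the linear alkyne keeps the C7 alkoxide away from the silyl ether.

Step 14
Reactants: 20 (6S,9R)-6-[(tert-butyldimethylsilyl)oxymethyl]-9-hydroxy-2,6-dimethyl-9-(2-methyl-1,3-dioxolan-2-yl)non-7-ynoic acid (C2 epimers)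
Product: 21 (6S,7Z,9R)-6-[(tert-butyldimethylsilyl)oxymethyl]-9-hydroxy-2,6-dimethyl-9-(2-methyl-1,3-dioxolan-2-yl)non-7-enoic acid (C2 epimers)
Conditions: H2 (1 atm), Pd/CaCO3 poisoned with Pb(OAc)2, quinoline, EtOAc, rt
Reagents that add atoms: none
Why: Lindlar semi-hydrogenation; syn delivery of hydrogen gives the Z-alkene that later turns H7 inward in the rearrangement.

Step 15
Reactants: 21 (6S,7Z,9R)-6-[(tert-butyldimethylsilyl)oxymethyl]-9-hydroxy-2,6-dimethyl-9-(2-methyl-1,3-dioxolan-2-yl)non-7-enoic acid (C2 epimers)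
Product: 23 (7S,8Z,10R)-7-[(tert-butyldimethylsilyl)oxymethyl]-3,7-dimethyl-10-(2-methyl-1,3-dioxolan-2-yl)-3,4,5,6,7,10-hexahydro-2H-oxecin-2-one (C3 epimers), via mixed anhydride 22 (not isolated)
Conditions: 2,4,6-Cl3C6H2COCl, Et3N, THF, rt; then slow addition to DMAP, toluene, 90 °C (about 1 mM)
Reagents that add atoms: none
Why: Yamaguchi macrolactonisation; the Z-alkene and the quaternary C10 (gem-disubstituent effect) fold the chain, and high dilution favours closure of the ten-membered lactone over oligomerisation.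

Step 16
Reactants: 23 (7S,8Z,10R)-7-[(tert-butyldimethylsilyl)oxymethyl]-3,7-dimethyl-10-(2-methyl-1,3-dioxolan-2-yl)-3,4,5,6,7,10-hexahydro-2H-oxecin-2-one (C3 epimers)
Product: 26 (1S,2R,3S)-3-[(tert-butyldimethylsilyl)oxymethyl]-1,3-dimethyl-2-[(E)-2-(2-methyl-1,3-dioxolan-2-yl)ethenyl]cyclohexane-1-carboxylic acid, via silyl ketene acetal 24 (not isolated), via silyl ester 25 (not isolated)
Conditions: LiN(i-Pr)2, t-BuMe2SiCl, THF/HMPA, −78 °C; then toluene, 100 °C; then K2CO3, MeOH/THF/H2O, rt
Reagents that add atoms: none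
Why: LiN(i-Pr)2 enolises the lactone at C4 and in situ O-silylation gives cyclic ketene acetal 24, whose C4=C19–O–C7–C6=C5 array undergoes a concerted suprafacial [3,3] shift on warming, forming C4–C5 and breaking O–C7 to leave silyl ester 25, which is hydrolysed on work-up. The closest known reaction type is the ring-contracting Ireland–Claisen rearrangement of macrolactone silyl ketene acetals to cis-2-alkenylcycloalkanecarboxylic acids. Ring A (C4, C3, C2, C1, C10, C5) closes by transannular C4–C5 bonding inside the ten-membered ring, a four-atom ring contraction that turns C19 and C6=C7 into exocyclic groups. C5 is controlled by the C7 carbinol centre through 1,3-chirality transfer, with H7 turned inward to avoid A(1,3) strain against C10 on the Z-alkene, which also makes the new C6=C7 alkene E. C4 is controlled by the ring: the lactone fixes the ketene acetal geometry (C3 cis to the ring oxygen) and allows only the boat transition state, so carboxyl and alkenyl end up cis. The step needs boat over chair and a matched C10; the three-carbon tether excludes the chair, and the (S)-C10 centre turns its methyl group toward the reacting array and the bulkier silyloxymethyl group away from it.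

Step 17
Reactants: 26 (1S,2R,3S)-3-[(tert-butyldimethylsilyl)oxymethyl]-1,3-dimethyl-2-[(E)-2-(2-methyl-1,3-dioxolan-2-yl)ethenyl]cyclohexane-1-carboxylic acid
Product: 28 (3S,3aR,4S,7aS)-4-[(tert-butyldimethylsilyl)oxymethyl]-3-[(S)-hydroxy(2-methyl-1,3-dioxolan-2-yl)methyl]-4,7a-dimethylhexahydro-2-benzofuran-1(3H)-one, via epoxy acid 27 (not isolated)
Conditions: 1,2:4,5-di-O-isopropylidene-D-erythro-2,3-hexodiulo-2,6-pyranose (D-fructose-derived Shi ketone, 0.5 equiv), KHSO5 (as 2KHSO5·KHSO4·K2SO4), K2CO3, Bu4NHSO4, MeCN/CH2(OMe)2/aq. Na2B4O7 buffer (pH 10.5), 0 °C; then pH 4 work-up and camphorsulfonic acid (cat.), CH2Cl2, rt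
Reagents that add atoms: potassium peroxymonosulfate, [K+].[O-]S(=O)(=O)OO
Why: Shi asymmetric epoxidation of the E-disubstituted alkene followed by 5-exo opening of the epoxy acid; the chiral dioxirane selects the alkene face (the sense this ketone shows with simple trans-alkenes corresponds to the (6R,7S)-epoxide), which fixes C7, and the carboxyl group attacks C6 with inversion to give the (6S)-lactone, attack at C7 being blocked by the adjacent ketal carbon.

Step 18
Reactants: 28 (3S,3aR,4S,7aS)-4-[(tert-butyldimethylsilyl)oxymethyl]-3-[(S)-hydroxy(2-methyl-1,3-dioxolan-2-yl)methyl]-4,7a-dimethylhexahydro-2-benzofuran-1(3H)-one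
Product: 29 (3S,3aR,4S,7aS)-3-[(S)-acetoxy(2-methyl-1,3-dioxolan-2-yl)methyl]-4-[(tert-butyldimethylsilyl)oxymethyl]-4,7a-dimethylhexahydro-2-benzofuran-1(3H)-one
Conditions: Ac2O, DMAP, pyridine, CH2Cl2, rt
Reagents that add atoms: acetic anhydride, CC(=O)OC(C)=O
Why: DMAP-catalysed acetylation of the secondary alcohol; installs the C7 acetate of the target, which also protects C7 during the later oxidations.

Step 19
Reactants: 29 (3S,3aR,4S,7aS)-3-[(S)-acetoxy(2-methyl-1,3-dioxolan-2-yl)methyl]-4-[(tert-butyldimethylsilyl)oxymethyl]-4,7a-dimethylhexahydro-2-benzofuran-1(3H)-one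
Product: 30 (3S,3aR,4S,7aS)-3-[(S)-acetoxy(2-methyl-1,3-dioxolan-2-yl)methyl]-4-(hydroxymethyl)-4,7a-dimethylhexahydro-2-benzofuran-1(3H)-one
Conditions: HF·pyridine, pyridine, THF, 0 °C to rt
Reagents that add atoms: none
Why: Fluoride-mediated cleavage of the primary silyl ether; the buffered reagent should leave the dioxolane, the acetate and the lactone untouched, and the C9 hydroxyl lies trans to C19 on ring A so it cannot translactonise.

Step 20
Reactants: 30 (3S,3aR,4S,7aS)-3-[(S)-acetoxy(2-methyl-1,3-dioxolan-2-yl)methyl]-4-(hydroxymethyl)-4,7a-dimethylhexahydro-2-benzofuran-1(3H)-one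
Product: 31 (3S,3aR,4S,7aS)-3-[(S)-acetoxy(2-methyl-1,3-dioxolan-2-yl)methyl]-4-formyl-4,7a-dimethylhexahydro-2-benzofuran-1(3H)-one
Conditions: Dess–Martin periodinane, NaHCO3, CH2Cl2, rt
Reagents that add atoms: none
Why: Dess–Martin oxidation of the neopentyl alcohol; the aldehyde on quaternary C10 cannot epimerise.

Step 21
Reactants: 32 2-(furan-3-yl)ethanol
Product: 33 3-(2-bromoethyl)furan
Conditions: CBr4, PPh3, CH2Cl2, 0 °C
Reagents that add atoms: carbon tetrabromide, BrC(Br)(Br)Br
Why: Appel bromination under neutral conditions that the furan tolerates.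

Step 22
Reactants: 31 (3S,3aR,4S,7aS)-3-[(S)-acetoxy(2-methyl-1,3-dioxolan-2-yl)methyl]-4-formyl-4,7a-dimethylhexahydro-2-benzofuran-1(3H)-one; 33 3-(2-bromoethyl)furan
Product: 35 (3S,3aR,4S,7aS)-3-[(S)-acetoxy(2-methyl-1,3-dioxolan-2-yl)methyl]-4-[3-(furan-3-yl)-1-hydroxypropyl]-4,7a-dimethylhexahydro-2-benzofuran-1(3H)-one (carbinol epimers), via Grignard reagent 34 (not isolated)
Conditions: 33, Mg, THF, rt; then addition to 31, THF, −78 °C
Reagents that add atoms: none
Why: Grignard addition to an aldehyde forms C9–C11; at −78 °C the aldehyde should react much faster than the acetate or the lactone with its quaternary α-carbon, and the unselectively formed carbinol centre is removed in step 23.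

Step 23
Reactants: 35 (3S,3aR,4S,7aS)-3-[(S)-acetoxy(2-methyl-1,3-dioxolan-2-yl)methyl]-4-[3-(furan-3-yl)-1-hydroxypropyl]-4,7a-dimethylhexahydro-2-benzofuran-1(3H)-one (carbinol epimers)
Product: 36 (3S,3aR,4S,7aS)-3-[(S)-acetoxy(2-methyl-1,3-dioxolan-2-yl)methyl]-4-[3-(furan-3-yl)propanoyl]-4,7a-dimethylhexahydro-2-benzofuran-1(3H)-one
Conditions: Dess–Martin periodinane, NaHCO3, CH2Cl2, rt
Reagents that add atoms: none
Why: Dess–Martin oxidation of the secondary alcohol to the C9 ketone under buffered conditions that spare the furan.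

Step 24
Reactants: 36 (3S,3aR,4S,7aS)-3-[(S)-acetoxy(2-methyl-1,3-dioxolan-2-yl)methyl]-4-[3-(furan-3-yl)propanoyl]-4,7a-dimethylhexahydro-2-benzofuran-1(3H)-one
Product: 37 (3S,3aR,4S,7aS)-3-[(S)-1-acetoxy-2-oxopropyl]-4-[3-(furan-3-yl)propanoyl]-4,7a-dimethylhexahydro-2-benzofuran-1(3H)-one (CNP0170401.2)
Conditions: p-TsOH (cat.), acetone/H2O, 40 °C
Reagents that add atoms: water, O
Why: Acid-catalysed ketal hydrolysis unveils the C8 ketone; the 3-alkylfuran, the acetate and the lactone should withstand these mild conditions, and dilute acid at this temperature should not enolise C7.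

**Compound list**

1 | diethyl methylmalonate | CCOC(=O)C(C)C(=O)OCC | starting material
2 | 1-bromo-3-chloropropane | ClCCCBr | starting material
3 | sodium enolate of 1 | CCOC(=O)[C-](C)C(=O)OCC.[Na+] | intermediate
4 | diethyl 2-(3-chloropropyl)-2-methylpropanedioate | CCOC(=O)C(C)(CCCCl)C(=O)OCC | intermediate
5 | 2-(3-chloropropyl)-2-methylpropane-1,3-diol | OCC(C)(CO)CCCCl | intermediate
6 | (2R)-5-chloro-2-(hydroxymethyl)-2-methylpentyl acetate | ClCCC[C@](C)(CO)COC(C)=O | intermediate
7 | (2S)-2-[(tert-butyldimethylsilyl)oxymethyl]-5-chloro-2-methylpentyl acetate | ClCCC[C@](C)(CO[Si](C)(C)C(C)(C)C)COC(C)=O | intermediate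
8 | (2S)-2-[(tert-butyldimethylsilyl)oxymethyl]-5-chloro-2-methylpentan-1-ol | ClCCC[C@](C)(CO[Si](C)(C)C(C)(C)C)CO | intermediate
9 | (2R)-2-[(tert-butyldimethylsilyl)oxymethyl]-5-chloro-2-methylpentanal | ClCCC[C@](C)(CO[Si](C)(C)C(C)(C)C)C=O | intermediate
10 | (2S)-tert-butyl{[2-(3-chloropropyl)-2-methylbut-3-yn-1-yl]oxy}dimethylsilane | ClCCC[C@](C)(CO[Si](C)(C)C(C)(C)C)C#C | intermediate
11 | ethyl pyruvate | CCOC(=O)C(C)=O | starting material
12 | ethyl 2-methyl-1,3-dioxolane-2-carboxylate | CCOC(=O)C1(C)OCCO1 | intermediate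
13 | N-methoxy-N,2-dimethyl-1,3-dioxolane-2-carboxamide | CON(C)C(=O)C1(C)OCCO1 | intermediate
14 | lithium acetylide of 10 | ClCCC[C@](C)(CO[Si](C)(C)C(C)(C)C)C#C[Li] | intermediate
15 | (4S)-4-[(tert-butyldimethylsilyl)oxymethyl]-7-chloro-4-methyl-1-(2-methyl-1,3-dioxolan-2-yl)hept-2-yn-1-one | ClCCC[C@](C)(CO[Si](C)(C)C(C)(C)C)C#CC(=O)C1(C)OCCO1 | intermediate
16 | (1R,4S)-4-[(tert-butyldimethylsilyl)oxymethyl]-7-chloro-4-methyl-1-(2-methyl-1,3-dioxolan-2-yl)hept-2-yn-1-ol | ClCCC[C@](C)(CO[Si](C)(C)C(C)(C)C)C#C[C@@H](O)C1(C)OCCO1 | intermediate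
17 | (1R,4S)-4-[(tert-butyldimethylsilyl)oxymethyl]-7-iodo-4-methyl-1-(2-methyl-1,3-dioxolan-2-yl)hept-2-yn-1-ol | ICCC[C@](C)(CO[Si](C)(C)C(C)(C)C)C#C[C@@H](O)C1(C)OCCO1 | intermediate
18 | propanoic acid | CCC(=O)O | starting material
19 | dilithium enediolate of propanoic acid | CC=C(O[Li])O[Li] | intermediate
20 | (6S,9R)-6-[(tert-butyldimethylsilyl)oxymethyl]-9-hydroxy-2,6-dimethyl-9-(2-methyl-1,3-dioxolan-2-yl)non-7-ynoic acid (C2 epimers) | OC(=O)C(C)CCC[C@](C)(CO[Si](C)(C)C(C)(C)C)C#C[C@@H](O)C1(C)OCCO1 | intermediate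
21 | (6S,7Z,9R)-6-[(tert-butyldimethylsilyl)oxymethyl]-9-hydroxy-2,6-dimethyl-9-(2-methyl-1,3-dioxolan-2-yl)non-7-enoic acid (C2 epimers) | OC(=O)C(C)CCC[C@](C)(CO[Si](C)(C)C(C)(C)C)/C=C\[C@@H](O)C1(C)OCCO1 | intermediate
22 | mixed anhydride of 21 with 2,4,6-trichlorobenzoic acid | O=C(OC(=O)c1c(Cl)cc(Cl)cc1Cl)C(C)CCC[C@](C)(CO[Si](C)(C)C(C)(C)C)/C=C\[C@@H](O)C1(C)OCCO1 | intermediate
23 | (7S,8Z,10R)-7-[(tert-butyldimethylsilyl)oxymethyl]-3,7-dimethyl-10-(2-methyl-1,3-dioxolan-2-yl)-3,4,5,6,7,10-hexahydro-2H-oxecin-2-one (C3 epimers; ten-membered lactone, C19 ester of the C7 alcohol) | CC1CCC[C@](C)(CO[Si](C)(C)C(C)(C)C)/C=C\[C@@H](OC1=O)C2(C)OCCO2 | intermediate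
24 | cyclic tert-butyldimethylsilyl ketene acetal of 23 (C3 of the chain cis to the ring oxygen) | C/C1=C(\O[Si](C)(C)C(C)(C)C)O[C@@H](C2(C)OCCO2)/C=C\[C@@](C)(CO[Si](C)(C)C(C)(C)C)CCC1 | intermediate
25 | tert-butyldimethylsilyl ester of 26 | CC(C)(C)[Si](C)(C)OC(=O)[C@@]1(C)CCC[C@](C)(CO[Si](C)(C)C(C)(C)C)[C@H]1/C=C/C2(C)OCCO2 | intermediate
26 | (1S,2R,3S)-3-[(tert-butyldimethylsilyl)oxymethyl]-1,3-dimethyl-2-[(E)-2-(2-methyl-1,3-dioxolan-2-yl)ethenyl]cyclohexane-1-carboxylic acid | OC(=O)[C@@]1(C)CCC[C@](C)(CO[Si](C)(C)C(C)(C)C)[C@H]1/C=C/C2(C)OCCO2 | intermediate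
27 | (1S,2R,3S)-3-[(tert-butyldimethylsilyl)oxymethyl]-1,3-dimethyl-2-[(2R,3S)-3-(2-methyl-1,3-dioxolan-2-yl)oxiran-2-yl]cyclohexane-1-carboxylic acid | OC(=O)[C@@]1(C)CCC[C@](C)(CO[Si](C)(C)C(C)(C)C)[C@H]1[C@H]2O[C@@H]2C3(C)OCCO3 | intermediate
28 | (3S,3aR,4S,7aS)-4-[(tert-butyldimethylsilyl)oxymethyl]-3-[(S)-hydroxy(2-methyl-1,3-dioxolan-2-yl)methyl]-4,7a-dimethylhexahydro-2-benzofuran-1(3H)-one | O[C@H](C1(C)OCCO1)[C@H]1OC(=O)[C@@]2(C)CCC[C@](C)(CO[Si](C)(C)C(C)(C)C)[C@@H]12 | intermediate
29 | (3S,3aR,4S,7aS)-3-[(S)-acetoxy(2-methyl-1,3-dioxolan-2-yl)methyl]-4-[(tert-butyldimethylsilyl)oxymethyl]-4,7a-dimethylhexahydro-2-benzofuran-1(3H)-one | CC(=O)O[C@H](C1(C)OCCO1)[C@H]1OC(=O)[C@@]2(C)CCC[C@](C)(CO[Si](C)(C)C(C)(C)C)[C@@H]12 | intermediate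
30 | (3S,3aR,4S,7aS)-3-[(S)-acetoxy(2-methyl-1,3-dioxolan-2-yl)methyl]-4-(hydroxymethyl)-4,7a-dimethylhexahydro-2-benzofuran-1(3H)-one | CC(=O)O[C@H](C1(C)OCCO1)[C@H]1OC(=O)[C@@]2(C)CCC[C@](C)(CO)[C@@H]12 | intermediate
31 | (3S,3aR,4S,7aS)-3-[(S)-acetoxy(2-methyl-1,3-dioxolan-2-yl)methyl]-4-formyl-4,7a-dimethylhexahydro-2-benzofuran-1(3H)-one | CC(=O)O[C@H](C1(C)OCCO1)[C@H]1OC(=O)[C@@]2(C)CCC[C@](C)(C=O)[C@@H]12 | intermediate
32 | 2-(furan-3-yl)ethanol | OCCc1ccoc1 | starting material
33 | 3-(2-bromoethyl)furan | BrCCc1ccoc1 | intermediate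
34 | 2-(furan-3-yl)ethylmagnesium bromide | Br[Mg]CCc1ccoc1 | intermediate
35 | (3S,3aR,4S,7aS)-3-[(S)-acetoxy(2-methyl-1,3-dioxolan-2-yl)methyl]-4-[3-(furan-3-yl)-1-hydroxypropyl]-4,7a-dimethylhexahydro-2-benzofuran-1(3H)-one (carbinol epimers) | CC(=O)O[C@H](C1(C)OCCO1)[C@H]1OC(=O)[C@@]2(C)CCC[C@](C)(C(O)CCc3ccoc3)[C@@H]12 | intermediate
36 | (3S,3aR,4S,7aS)-3-[(S)-acetoxy(2-methyl-1,3-dioxolan-2-yl)methyl]-4-[3-(furan-3-yl)propanoyl]-4,7a-dimethylhexahydro-2-benzofuran-1(3H)-one | CC(=O)O[C@H](C1(C)OCCO1)[C@H]1OC(=O)[C@@]2(C)CCC[C@](C)(C(=O)CCc3ccoc3)[C@@H]12 | intermediate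
37 | (3S,3aR,4S,7aS)-3-[(S)-1-acetoxy-2-oxopropyl]-4-[3-(furan-3-yl)propanoyl]-4,7a-dimethylhexahydro-2-benzofuran-1(3H)-one (CNP0170401.2) | CC(=O)O[C@H](C(C)=O)[C@H]1OC(=O)[C@@]2(C)CCC[C@](C)(C(=O)CCc3ccoc3)[C@@H]12 | target

**Step count**

Total step count: 24. Longest linear sequence: 21 steps (steps 1–7, 10–20 and 22–24).

**Steps most likely to fail**

Step 15. Acylation of the hindered C7 hydroxyl, which sits beside the ketal carbon, by the mixed anhydride may be slow, so that even at high dilution intermolecular esterification to diolides and oligomers outruns closure of the ten-membered ring. The fallback makes the hindered ester bond intermolecularly and closes the ring by olefin metathesis at the unhindered C2–C3 position. It sets out from iodide 17. Elimination with t-BuOK (THF, 0 °C) turns the iodopropyl chain into an allyl group and gives (1R,4S)-4-[(tert-butyldimethylsilyl)oxymethyl]-4-methyl-1-(2-methyl-1,3-dioxolan-2-yl)hept-6-en-2-yn-1-ol F1. Lindlar semi-hydrogenation gives the (2Z)-dienol F2. Esterification with commercial 2-methylbut-3-enoic acid (DCC, DMAP) gives the 2-methylbut-3-enoate F3. Ring-closing metathesis with the second-generation Grubbs catalyst RuCl2(=CHPh)(H2IMes)(PCy3) in dilute toluene gives the ten-membered dienyl lactone F4. Diimide (2-nitrobenzenesulfonyl hydrazide, Et3N) should then saturate the unhindered C2=C3 alkene in preference to the Z-C5=C6 alkene wedged between C10 and C7, which returns to lactone 23.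

Step 16. Bond formation between the fully substituted ketene acetal carbon C4 and C5, which is flanked by quaternary C10, may be too slow in the boat transition state, so that the ketene acetal is lost by C-silylation or hydrolysis before it rearranges. The fallback runs the same ring contraction on the lactone that lacks the C4 methyl group and introduces that methyl group afterwards on the bicyclic lactone enolate. It sets out from iodide 17. Alkylation with the dianion of acetic acid gives the C2-demethyl ynoic acid F5. Lindlar reduction gives the Z-seco acid F6. Yamaguchi closure gives the C3-demethyl ten-membered lactone F7. Ring contraction with LiN(i-Pr)2 and t-BuMe2SiCl gives the cis cyclohexanecarboxylic acid F8. Shi epoxidation with lactonisation as in step 17 gives the 7a-demethyl hydroxy lactone F9. Double deprotonation (LiN(i-Pr)2, 2.2 equiv, THF, −78 °C) followed by MeI should methylate C4 on the convex face of the cis-fused lactone, opposite to C10 and the C7 branch, which returns to hydroxy lactone 28.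

Step 17. Oxygen transfer from the chiral dioxirane to an alkene flanked by the C5 ring carbon and the ketal carbon may be slow, so that catalyst decomposition and unselective background oxidation erode the facial selectivity. The fallback is a substrate-controlled sequence through an iodolactone. It sets out from acid 26. Iodolactonisation (I2, NaHCO3, MeCN, 0 °C) is expected to give the iodolactone F10, with the C7 branch on the convex face (the C6 epimer of the target series) and iodine anti to the lactone oxygen. K2CO3 in MeOH opens the lactone, and the C6 alkoxide displaces iodide at C7 with inversion to give the epoxy methyl ester F11, which carries the same epoxide as 27. Camphorsulfonic acid in CH2Cl2 then closes the lactone with inversion at C6 and loss of methanol, which returns to hydroxy lactone 28.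

**Further compounds**

F1 | step 15 | (1R,4S)-4-[(tert-butyldimethylsilyl)oxymethyl]-4-methyl-1-(2-methyl-1,3-dioxolan-2-yl)hept-6-en-2-yn-1-ol | C=CC[C@](C)(CO[Si](C)(C)C(C)(C)C)C#C[C@@H](O)C1(C)OCCO1
F2 | step 15 | (1R,2Z,4S)-4-[(tert-butyldimethylsilyl)oxymethyl]-4-methyl-1-(2-methyl-1,3-dioxolan-2-yl)hepta-2,6-dien-1-ol | C=CC[C@](C)(CO[Si](C)(C)C(C)(C)C)/C=C\[C@@H](O)C1(C)OCCO1
F3 | step 15 | 2-methylbut-3-enoate ester of F2 (ester at the C7 hydroxyl) | C=CC[C@](C)(CO[Si](C)(C)C(C)(C)C)/C=C\[C@@H](OC(=O)C(C)C=C)C1(C)OCCO1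
F4 | step 15 | (7S,8Z,10R)-7-[(tert-butyldimethylsilyl)oxymethyl]-3,7-dimethyl-10-(2-methyl-1,3-dioxolan-2-yl)-3,6,7,10-tetrahydro-2H-oxecin-2-one (C3 epimers, C4=C5 geometry open) | CC1C=CC[C@](C)(CO[Si](C)(C)C(C)(C)C)/C=C\[C@@H](OC1=O)C2(C)OCCO2
F5 | step 16 | (6S,9R)-6-[(tert-butyldimethylsilyl)oxymethyl]-9-hydroxy-6-methyl-9-(2-methyl-1,3-dioxolan-2-yl)non-7-ynoic acid | OC(=O)CCCC[C@](C)(CO[Si](C)(C)C(C)(C)C)C#C[C@@H](O)C1(C)OCCO1
F6 | step 16 | (6S,7Z,9R)-6-[(tert-butyldimethylsilyl)oxymethyl]-9-hydroxy-6-methyl-9-(2-methyl-1,3-dioxolan-2-yl)non-7-enoic acid | OC(=O)CCCC[C@](C)(CO[Si](C)(C)C(C)(C)C)/C=C\[C@@H](O)C1(C)OCCO1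
F7 | step 16 | (7S,8Z,10R)-7-[(tert-butyldimethylsilyl)oxymethyl]-7-methyl-10-(2-methyl-1,3-dioxolan-2-yl)-3,4,5,6,7,10-hexahydro-2H-oxecin-2-one | O=C1CCCC[C@](C)(CO[Si](C)(C)C(C)(C)C)/C=C\[C@@H](O1)C2(C)OCCO2
F8 | step 16 | 1-demethyl analogue of 26 (carboxyl cis to the alkenyl group) | OC(=O)[C@H]1CCC[C@](C)(CO[Si](C)(C)C(C)(C)C)[C@H]1/C=C/C2(C)OCCO2
F9 | step 16 | 7a-demethyl analogue of 28 (cis-fused lactone) | O[C@H](C1(C)OCCO1)[C@H]1OC(=O)[C@H]2CCC[C@](C)(CO[Si](C)(C)C(C)(C)C)[C@@H]12
F10 | step 17 | iodolactone: C3 epimer of the lactone skeleton of 28 with iodine in place of the side-chain hydroxyl, iodine anti to the lactone oxygen | I[C@@H](C1(C)OCCO1)[C@@H]1OC(=O)[C@@]2(C)CCC[C@](C)(CO[Si](C)(C)C(C)(C)C)[C@@H]12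
F11 | step 17 | methyl ester of epoxy acid 27 | COC(=O)[C@@]1(C)CCC[C@](C)(CO[Si](C)(C)C(C)(C)C)[C@H]1[C@H]2O[C@@H]2C3(C)OCCO3
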